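Ring C is disconnected at O1–C2 and C3–C4. The C2–C3 fragment between these bonds, with ring B on C2 and oxygen on C3, is an (E)-β-acetoxystyrene, and the O1–C8a–C4a–C4 array is an ortho-quinone methide of ring A. One chiral-acid-catalysed oxa-[4+2] cycloaddition therefore closes the pyran, makes both bonds and sets C2 and C3 (trans, single enantiomer); C4 arrives as a methyl ether and is corrected afterwards through a cis-fused acetoxonium ion. The cycloaddition precursor is the dimethyl acetal of the fully substituted ring A salicylaldehyde (free phenol, 5-OMe, 7-OTIPS, 8-prenyl), ionised by a BINOL N-triflyl phosphoramide.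

Key step: step 9

Assumptions: 2,4-dihydroxy-6-methoxybenzaldehyde is taken as a purchasable catalogue compound, and the (R)-catalyst is taken to give the (2R,3S) series (if the sense of induction is opposite, the (S)-catalyst is used).

Step 1
Reactants: 1 2,4-dihydroxy-6-methoxybenzaldehyde
Product: 2 2-hydroxy-6-methoxy-4-(triisopropylsilyloxy)benzaldehyde
Conditions: TIPSCl (1.05 equiv), imidazole, DMF, 0 °C
Reagents that add atoms: chlorotriisopropylsilane (TIPSCl), CC(C)[Si](Cl)(C(C)C)C(C)C
Why: Silyl ether formation should be selective for the 4-OH because the 2-OH is hydrogen-bonded to and flanked by the formyl group, and TIPS rather than a smaller silyl group is chosen so that the ether survives the later base, acid and cation chemistry.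

Step 2
Reactants: 3 2-methylbut-3-en-2-ol
Product: 5 tert-butyl 2-methylbut-3-en-2-yl carbonate, via lithium alkoxide 4 (not isolated)
Conditions: n-BuLi, THF, 0 °C; then Boc2O, 0 °C → rt
Reagents that add atoms: di-tert-butyl dicarbonate (Boc2O), CC(C)(C)OC(=O)OC(=O)OC(C)(C)C
Why: The tertiary alcohol is deprotonated and the alkoxide is acylated by Boc2O (alkoxycarbonylation), the usual way to an allylic carbonate for palladium chemistry.

Step 3
Reactants: 2 2-hydroxy-6-methoxy-4-(triisopropylsilyloxy)benzaldehyde; 5 tert-butyl 2-methylbut-3-en-2-yl carbonate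
Product: 6 2-methoxy-6-(2-methylbut-3-en-2-yloxy)-4-(triisopropylsilyloxy)benzaldehyde
Conditions: Pd(PPh3)4 (2 mol%), THF, 0 °C
Reagents that add atoms: none
Why: Tsuji–Trost O-allylation, in which zerovalent palladium ionises 5 with loss of CO2, the tert-butoxide released deprotonates the only free phenol, and the phenoxide attacks the more substituted terminus of the 1,1-dimethylallyl palladium complex under kinetic control to give the tertiary aryl ether.

Step 4
Reactants: 6 2-methoxy-6-(2-methylbut-3-en-2-yloxy)-4-(triisopropylsilyloxy)benzaldehyde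
Product: 8 2-hydroxy-6-methoxy-3-(3-methylbut-2-en-1-yl)-4-(triisopropylsilyloxy)benzaldehyde, via Claisen dienone 7 (not isolated)
Conditions: PhMe, 110 °C, sealed tube
Reagents that add atoms: none
Why: Aromatic Claisen rearrangement, accelerated by the gem-dimethyl group, delivers the allyl unit with transposition to C3, the only free ortho position, so the normal prenyl group ends up between the two ring oxygens and dienone 7 tautomerises to the chelated phenol.

Step 5
Reactants: 8 2-hydroxy-6-methoxy-3-(3-methylbut-2-en-1-yl)-4-(triisopropylsilyloxy)benzaldehyde; 9 trimethyl orthoformate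
Product: 10 2-(dimethoxymethyl)-3-methoxy-6-(3-methylbut-2-en-1-yl)-5-(triisopropylsilyloxy)phenol
Conditions: 9 (neat, excess), PPTS (5 mol%), 0 °C → rt; Et3N quench, filtration through basic Al2O3, used at once
Reagents that add atoms: none
Why: Acid-catalysed acetalisation driven by the orthoformate, with PPTS too weak to cyclise the phenol onto the prenyl group or to cleave the aryl TIPS ether, and the labile electron-rich acetal taken on crude.

Step 6
Reactants: 11 4-hydroxybenzaldehyde
Product: 12 4-(triisopropylsilyloxy)benzaldehyde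
Conditions: TIPSCl, imidazole, DMF, rt
Reagents that add atoms: chlorotriisopropylsilane (TIPSCl), CC(C)[Si](Cl)(C(C)C)C(C)C
Why: Standard phenol silylation (silyl ether formation), using the same TIPS group as on ring A so that one final operation frees both phenols and ring B is a strong cation-stabilising donor.

Step 7
Reactants: 12 4-(triisopropylsilyloxy)benzaldehyde; 13 bis(4,4,5,5-tetramethyl-1,3,2-dioxaborolan-2-yl)methane
Product: 15 4,4,5,5-tetramethyl-2-[(E)-2-(4-(triisopropylsilyloxy)phenyl)ethenyl]-1,3,2-dioxaborolane, via lithiated diborylmethane 14 (not isolated)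
Conditions: 13, LiTMP, THF, 0 °C; then 12, −78 °C → rt
Reagents that add atoms: none
Why: Boron–Wittig olefination, in which the α-boryl carbanion 14 adds to the aldehyde and syn B–O elimination from the adduct gives the alkenyl boronate, the (E)-isomer being strongly favoured for aryl aldehydes.

Step 8
Reactants: 15 4,4,5,5-tetramethyl-2-[(E)-2-(4-(triisopropylsilyloxy)phenyl)ethenyl]-1,3,2-dioxaborolane
Product: 16 (E)-2-[4-(triisopropylsilyloxy)phenyl]ethenyl acetate
Conditions: Cu(OAc)2 (2 equiv), DMAP (0.2 equiv), 4 Å MS, MeCN, air, 40 °C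
Reagents that add atoms: copper diacetate Cu(OAc)2, CC(=O)[O-].CC(=O)[O-].[Cu+2]
Why: Chan–Lam–Evans C–O coupling, in which the alkenyl group passes from boron to divalent copper and reductive elimination from a trivalent copper acetate forms the C–O bond with retention of the (E)-geometry.

Step 9
Reactants: 10 2-(dimethoxymethyl)-3-methoxy-6-(3-methylbut-2-en-1-yl)-5-(triisopropylsilyloxy)phenol; 16 (E)-2-[4-(triisopropylsilyloxy)phenyl]ethenyl acetate
Product: 18 (2R,3S,4RS)-3-acetoxy-4,5-dimethoxy-8-(3-methylbut-2-en-1-yl)-7-(triisopropylsilyloxy)-2-[4-(triisopropylsilyloxy)phenyl]chroman (2,3-trans; both C4 epimers), via ortho-quinone methide 17 (not isolated)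
Conditions: (R)-3,3'-bis(2,4,6-triisopropylphenyl)-1,1'-binaphthyl-2,2'-diyl N-triflylphosphoramide (10 mol%), 16 (2 equiv), 5 Å MS, PhMe, −60 °C; Et3N quench
Reagents that add atoms: none
Why: Proposed new method: the phosphoramide protonates one acetal oxygen of 10, methanol leaves into the sieves, and the resulting aryl(methoxy)carbenium ion, which is O-protonated ortho-quinone methide 17 stabilised by 5-OMe and 7-OTIPS, stays hydrogen-bonded and ion-paired to the chiral anion, whereupon the acetoxy-bearing carbon of 16 bonds to C4 and the phenol oxygen closes onto the benzylic carbon. The closest known reaction types are chiral phosphoric acid catalysed [4+2] cycloadditions of in situ ortho-quinone methides with electron-rich alkenes and achiral acid-promoted chroman formation from salicylaldehyde acetals and styrenes; an enol ester dienophile on an acetal-derived, 4-oxygenated quinone methide has not been shown in asymmetric form. Ring C closes by an asynchronous inverse-electron-demand oxa-[4+2] cycloaddition (C3–C4 leading, O1–C2 following; at the stepwise limit a six-membered collapse of the phenol oxygen onto the C2 benzylic cation). The 2,3-trans relationship follows from suprafacial addition across the (E)-alkene and is also the diequatorial outcome of a stepwise closure; the absolute configuration at C2 and C3 (2R,3S) is set by the alkene approaching the face of the ion-paired heterodiene left open by the 3,3'-aryl groups of the catalyst, and C4 is deliberately left uncontrolled. The step needs regioselectivity (aryl on C2, acetoxy on C3), which the 4-silyloxyphenyl group should secure because it stabilises positive charge at C2 far better than acetoxy would at C3, and chemoselectivity over prenyl protonation, loss of silicon from the para-silyloxy cations and Friedel–Crafts attack at C6–H, which the low temperature, the bulky TIPS groups, the excess of 16 and the removal of methanol are meant to secure.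

Step 10
Reactants: 18 (2R,3S,4RS)-3-acetoxy-4,5-dimethoxy-8-(3-methylbut-2-en-1-yl)-7-(triisopropylsilyloxy)-2-[4-(triisopropylsilyloxy)phenyl]chroman
Product: 22 (2R,3S,4S)-5-methoxy-8-(3-methylbut-2-en-1-yl)-7-(triisopropylsilyloxy)-2-[4-(triisopropylsilyloxy)phenyl]chroman-3,4-diol (2,3-trans-3,4-cis), via acetoxonium triflate 19 (not isolated), via 3-O-acetate 20 (not isolated), via 4-O-acetate 21 (not isolated)
Conditions: TMSOTf (1.2 equiv), 2,6-di-tert-butyl-4-methylpyridine, CH2Cl2, −78 °C; THF–H2O, −78 → 0 °C; then K2CO3, MeOH, 0 °C → rt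
Reagents that add atoms: none
Why: TMSOTf removes the C4 methoxy group of either epimer as TMSOMe to give a benzylic cation stabilised by 5-OMe, 7-OTIPS and O1, the neighbouring 3-acetate captures it on its own face as the cis-fused dioxolanylium ion 19, water attacks the acyloxonium carbon (Woodward-type hydrolysis, the water oxygen leaving later in methyl acetate) so that the orthoacid collapses to the cis-hydroxy acetates 20 and 21 with the C4–O bond cis to C3–O (4S), and K2CO3/MeOH transesterification frees diol 22 without touching the aryl TIPS ethers.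

Step 11
Reactants: 22 (2R,3S,4S)-5-methoxy-8-(3-methylbut-2-en-1-yl)-7-(triisopropylsilyloxy)-2-[4-(triisopropylsilyloxy)phenyl]chroman-3,4-diol
Product: 23 5-O-methyl-8-prenylafzelechin-4β-ol, (2R,3S,4S)-2-(4-hydroxyphenyl)-5-methoxy-8-(3-methylbut-2-en-1-yl)chroman-3,4,7-triol
Conditions: Bu4NF (2.5 equiv), AcOH (2.5 equiv), THF, 0 °C; pH 7 buffer work-up
Reagents that add atoms: none
Why: Fluoride cleaves both aryl Si–O bonds (silyl ether deprotection driven by Si–F bond formation), and the acetic acid buffer keeps the freed phenols protonated, so that no phenoxide can expel the C4 hydroxyl or open ring C at C2 and the three stereocentres stay as set.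

Compound list
1 | 2,4-dihydroxy-6-methoxybenzaldehyde | COc1cc(O)cc(O)c1C=O | starting material
2 | 2-hydroxy-6-methoxy-4-(triisopropylsilyloxy)benzaldehyde | COc1cc(O[Si](C(C)C)(C(C)C)C(C)C)cc(O)c1C=O | intermediate
3 | 2-methylbut-3-en-2-ol | C=CC(C)(C)O | starting material
4 | lithium 2-methylbut-3-en-2-olate (not isolated) | C=CC(C)(C)[O-].[Li+] | intermediate
5 | tert-butyl 2-methylbut-3-en-2-yl carbonate | C=CC(C)(C)OC(=O)OC(C)(C)C | intermediate
6 | 2-methoxy-6-(2-methylbut-3-en-2-yloxy)-4-(triisopropylsilyloxy)benzaldehyde | COc1cc(O[Si](C(C)C)(C(C)C)C(C)C)cc(OC(C)(C)C=C)c1C=O | intermediate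
7 | Claisen dienone, 2-formyl-3-methoxy-6-(3-methylbut-2-en-1-yl)-5-(triisopropylsilyloxy)cyclohexa-2,4-dien-1-one, racemic at C6 (not isolated) | COC1=C(C=O)C(=O)C(CC=C(C)C)C(O[Si](C(C)C)(C(C)C)C(C)C)=C1 | intermediate
8 | 2-hydroxy-6-methoxy-3-(3-methylbut-2-en-1-yl)-4-(triisopropylsilyloxy)benzaldehyde | COc1cc(O[Si](C(C)C)(C(C)C)C(C)C)c(CC=C(C)C)c(O)c1C=O | intermediate
9 | trimethyl orthoformate | COC(OC)OC | starting material
10 | 2-(dimethoxymethyl)-3-methoxy-6-(3-methylbut-2-en-1-yl)-5-(triisopropylsilyloxy)phenol | COc1cc(O[Si](C(C)C)(C(C)C)C(C)C)c(CC=C(C)C)c(O)c1C(OC)OC | intermediate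
11 | 4-hydroxybenzaldehyde | O=Cc1ccc(O)cc1 | starting material
12 | 4-(triisopropylsilyloxy)benzaldehyde | O=Cc1ccc(O[Si](C(C)C)(C(C)C)C(C)C)cc1 | intermediate
13 | bis(4,4,5,5-tetramethyl-1,3,2-dioxaborolan-2-yl)methane | CC1(C)OB(CB2OC(C)(C)C(C)(C)O2)OC1(C)C | starting material
14 | lithio-bis(4,4,5,5-tetramethyl-1,3,2-dioxaborolan-2-yl)methane (not isolated) | [Li]C(B1OC(C)(C)C(C)(C)O1)B1OC(C)(C)C(C)(C)O1 | intermediate
15 | 4,4,5,5-tetramethyl-2-[(E)-2-(4-(triisopropylsilyloxy)phenyl)ethenyl]-1,3,2-dioxaborolane | CC1(C)OB(/C=C/c2ccc(O[Si](C(C)C)(C(C)C)C(C)C)cc2)OC1(C)C | intermediate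
16 | (E)-2-[4-(triisopropylsilyloxy)phenyl]ethenyl acetate | CC(=O)O/C=C/c1ccc(O[Si](C(C)C)(C(C)C)C(C)C)cc1 | intermediate
17 | 4-methoxy ortho-quinone methide, 5-methoxy-6-(methoxymethylidene)-2-(3-methylbut-2-en-1-yl)-3-(triisopropylsilyloxy)cyclohexa-2,4-dien-1-one; reacts as its O-protonated form ion-paired with the catalyst anion (not isolated) | COC=C1C(=O)C(CC=C(C)C)=C(O[Si](C(C)C)(C(C)C)C(C)C)C=C1OC | intermediate
18 | (2R,3S,4RS)-3-acetoxy-4,5-dimethoxy-8-(3-methylbut-2-en-1-yl)-7-(triisopropylsilyloxy)-2-[4-(triisopropylsilyloxy)phenyl]chroman, 2,3-trans, C4 epimers | COc1cc(O[Si](C(C)C)(C(C)C)C(C)C)c(CC=C(C)C)c2c1C(OC)[C@H](OC(C)=O)[C@@H](c1ccc(O[Si](C(C)C)(C(C)C)C(C)C)cc1)O2 | intermediate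
19 | cis-fused 2-methyl-1,3-dioxolan-2-ylium triflate spanning O3–C3–C4–O4 of the flavan, aryl at C2 trans to O3 (not isolated) | COc1cc(O[Si](C(C)C)(C(C)C)C(C)C)c(CC=C(C)C)c2c1[C@@H]3[O+]=C(C)O[C@@H]3[C@@H](c1ccc(O[Si](C(C)C)(C(C)C)C(C)C)cc1)O2.[O-]S(=O)(=O)C(F)(F)F | intermediate
20 | (2R,3S,4S)-3-acetoxy-4-hydroxy-5-methoxy-8-(3-methylbut-2-en-1-yl)-7-(triisopropylsilyloxy)-2-[4-(triisopropylsilyloxy)phenyl]chroman, 2,3-trans-3,4-cis (not isolated) | COc1cc(O[Si](C(C)C)(C(C)C)C(C)C)c(CC=C(C)C)c2c1[C@H](O)[C@H](OC(C)=O)[C@@H](c1ccc(O[Si](C(C)C)(C(C)C)C(C)C)cc1)O2 | intermediate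
21 | 4-O-acetyl regioisomer of 20, 4-acetoxy-3-hydroxy, same arrangement in space (not isolated) | COc1cc(O[Si](C(C)C)(C(C)C)C(C)C)c(CC=C(C)C)c2c1[C@H](OC(C)=O)[C@H](O)[C@@H](c1ccc(O[Si](C(C)C)(C(C)C)C(C)C)cc1)O2 | intermediate
22 | (2R,3S,4S)-5-methoxy-8-(3-methylbut-2-en-1-yl)-7-(triisopropylsilyloxy)-2-[4-(triisopropylsilyloxy)phenyl]chroman-3,4-diol, 2,3-trans-3,4-cis | COc1cc(O[Si](C(C)C)(C(C)C)C(C)C)c(CC=C(C)C)c2c1[C@H](O)[C@H](O)[C@@H](c1ccc(O[Si](C(C)C)(C(C)C)C(C)C)cc1)O2 | intermediate
23 | 5-O-methyl-8-prenylafzelechin-4β-ol, (2R,3S,4S)-2-(4-hydroxyphenyl)-5-methoxy-8-(3-methylbut-2-en-1-yl)chroman-3,4,7-triol | COc1cc(O)c(CC=C(C)C)c2c1[C@H](O)[C@H](O)[C@@H](c1ccc(O)cc1)O2 | target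

Total step count: 11. Longest linear sequence: 7 steps (steps 1, 3, 4, 5, 9, 10, 11).

Steps most likely to fail

1. Step 9 (the step labelled as a proposed new method). The ion pair may be too loose and give poor facial selectivity, or the cation may be diverted into Friedel–Crafts self-condensation at C6–H or acid-mediated cyclisation of the phenol onto the prenyl group. The fallback uses known reactions only and avoids the quinone methide. It sets out from boronate 15 and aldehyde 8. Iododeboronation of 15 (I2, NaOH, THF, 0 °C) with retention should give (E)-1-(2-iodoethenyl)-4-(triisopropylsilyloxy)benzene F1. Iodine–lithium exchange (t-BuLi, Et2O, −78 °C) gives (E)-2-[4-(triisopropylsilyloxy)phenyl]ethenyllithium F2, of which slightly more than two equivalents are added to 8 (the first deprotonates the phenol) to give the racemic (E)-allylic alcohol F3. Sharpless kinetic resolution (Ti(OiPr)4, L-(+)-DIPT, t-BuOOH, 4 Å MS, CH2Cl2, −20 °C) is hydroxyl-directed and so should leave the prenyl alkene alone; by the Sharpless mnemonic it should epoxidise the (R)-alcohol to the erythro epoxy alcohol F4. The ortho-phenol then opens the trans-epoxide at the benzylic carbon with inversion (6-endo, assisted by the titanium alkoxide or a trace of PPTS). This gives the 2,3-trans-3,4-cis diol directly and returns to the route at 22.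

2. Step 10. Water may capture the open C4 benzylic cation rather than the acyloxonium carbon, which would erode the cis selectivity and give the 3,4-trans diol. The fallback replaces neighbouring-group control by thermodynamic control. It sets out from 18: methanolysis (K2CO3, MeOH, 0 °C) removes the acetate to give the (2R,3S,4RS)-3-hydroxy-4-methoxy flavan F5. Solvolysis in THF–H2O–AcOH at rt then exchanges the labile C4 methyl ether for hydroxyl under equilibrating conditions. This is the known acid-mediated C4 epimerisation of 2,3-trans-flavan-3,4-diols, which should settle on the 3,4-cis isomer because the quasi-axial C4–OH avoids the peri interaction with 5-OMe. The fallback returns to the route at 22.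

3. Step 3. The palladium catalyst may re-ionise the tertiary ether of this acidic ortho-formyl phenol, so that the product drifts to the linear prenyl ether, which would rearrange to the wrong skeleton in step 4. The fallback sets out from 2 and builds the same ether without palladium. Copper-catalysed propargylation (3-chloro-3-methylbut-1-yne, DBU, CuCl2 (cat.), MeCN, 0 °C) should give 2-methoxy-6-(2-methylbut-3-yn-2-yloxy)-4-(triisopropylsilyloxy)benzaldehyde F6. Semi-hydrogenation (H2, Pd/CaCO3 poisoned with Pb(OAc)2, quinoline, EtOAc) then returns to the route at 6.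

Further compounds
F1 | step 9 | (E)-1-(2-iodoethenyl)-4-(triisopropylsilyloxy)benzene | I/C=C/c1ccc(O[Si](C(C)C)(C(C)C)C(C)C)cc1
F2 | step 9 | (E)-2-[4-(triisopropylsilyloxy)phenyl]ethenyllithium | [Li]/C=C/c1ccc(O[Si](C(C)C)(C(C)C)C(C)C)cc1
F3 | step 9 | racemic (E)-1-[2-hydroxy-6-methoxy-3-(3-methylbut-2-en-1-yl)-4-(triisopropylsilyloxy)phenyl]-3-[4-(triisopropylsilyloxy)phenyl]prop-2-en-1-ol | COc1cc(O[Si](C(C)C)(C(C)C)C(C)C)c(CC=C(C)C)c(O)c1C(O)/C=C/c1ccc(O[Si](C(C)C)(C(C)C)C(C)C)cc1
F4 | step 9 | erythro trans-epoxy alcohol of F3, carbinol carbon (S), configured for inversion at the benzylic carbon to give 22 | COc1cc(O[Si](C(C)C)(C(C)C)C(C)C)c(CC=C(C)C)c(O)c1[C@H](O)[C@@H]1O[C@H]1c1ccc(O[Si](C(C)C)(C(C)C)C(C)C)cc1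
F5 | step 10 | (2R,3S,4RS)-4,5-dimethoxy-8-(3-methylbut-2-en-1-yl)-7-(triisopropylsilyloxy)-2-[4-(triisopropylsilyloxy)phenyl]chroman-3-ol | COc1cc(O[Si](C(C)C)(C(C)C)C(C)C)c(CC=C(C)C)c2c1C(OC)[C@H](O)[C@@H](c1ccc(O[Si](C(C)C)(C(C)C)C(C)C)cc1)O2
F6 | step 3 | 2-methoxy-6-(2-methylbut-3-yn-2-yloxy)-4-(triisopropylsilyloxy)benzaldehyde | COc1cc(O[Si](C(C)C)(C(C)C)C(C)C)cc(OC(C)(C)C#C)c1C=O
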